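**Retrosynthetic overview**
1. Rings A and B are bought intact as 2,4,5-trimethoxyacetophenone 1 and methyl 2,3,4-trimethoxybenzoate 2; ring C is the only ring formed.
2. A Claisen C–C disconnection joins 1 and 2 to the 1,3-diketone 4 (through its sodium enolate 3).
3. Key disconnection: the aryl C–O bond O1–C8a of ring C, closed from 4 by dehydrogenative C–H/O–H coupling to hexamethoxyflavone 5.
4. Last disconnection: the O–CH3 bond at O-5; chelation-controlled demethylation of 5 (through boron chelate 6) gives serpyllin 7.

Assumption: serpyllin has no stereocentre or stereogenic axis, so "single enantiomer" is read as the single achiral constitution given; 1 and 2 are taken as catalogue chemicals.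

**Step 1**
Reactants: 1 2,4,5-trimethoxyacetophenone; 2 methyl 2,3,4-trimethoxybenzoate
Product: 4 1-(2,4,5-trimethoxyphenyl)-3-(2,3,4-trimethoxyphenyl)propane-1,3-dione, via sodium enolate 3 (not isolated)
Conditions: NaH (2.5 equiv), THF, reflux, 6 h (1 added slowly to 2/NaH); then 1 M HCl, 0 °C
Reagents that add atoms: none
Why: Crossed Claisen condensation of the methyl ketone enolate with a non-enolisable ester, driven to completion by irreversible deprotonation of the product to the chelated sodium diketonate 3, which the acid quench converts to 4.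

**Step 2**
Reactants: 4 1-(2,4,5-trimethoxyphenyl)-3-(2,3,4-trimethoxyphenyl)propane-1,3-dione
Product: 5 5,7,8-trimethoxy-2-(2,3,4-trimethoxyphenyl)-4H-chromen-4-one
Conditions: 9-mesityl-3,6-di-tert-butyl-10-phenylacridinium tetrafluoroborate (5 mol%), Co(dmgH)2(py)Cl (8 mol%; dmgH = dimethylglyoximate monoanion, py = pyridine), 4 Å MS, ClCH2CH2Cl/(CF3)2CHOH 4:1, 0.05 M, 450 nm LEDs, Ar, 25 °C, 24 h
Reagents that add atoms: none
Why: Proposed new method: an acceptorless dehydrogenative aryl C–H/enol O–H coupling in which the excited acridinium (about +2.1 V vs SCE) removes one electron from the 1,2,4-trioxygenated ring A, estimated about 0.3 V easier to oxidise than the 1,2,3-trioxygenated ring B, so the hole sits on ring A; the enol oxygen on the ring-B-bearing carbon then attacks the only ring-A carbon that carries hydrogen ortho to the ketone (future C-8a) through a six-membered transition state, proton loss gives a cyclohexadienyl radical, and the cobaloxime (trivalent cobalt reduced to divalent cobalt by the acridine radical) takes up that hydrogen and releases H2, so no stoichiometric oxidant is present to attack the para-dimethoxy ring of 5; the closest known reaction types are acridinium/cobaloxime arene radical-cation C–H amination and etherification with hydrogen evolution, dehydrogenative lactonisation of biaryl-2-carboxylic acids, and the oxidative cyclisation of hydroxybenzophenones to xanthones.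

**Step 3**
Reactants: 5 5,7,8-trimethoxy-2-(2,3,4-trimethoxyphenyl)-4H-chromen-4-one
Product: 7 serpyllin (5-hydroxy-7,8-dimethoxy-2-(2,3,4-trimethoxyphenyl)-4H-chromen-4-one), via dichloroboron chelate 6 (not isolated)
Conditions: BCl3 (1.5 equiv, 1 M in CH2Cl2), CH2Cl2, −78 °C to 0 °C, 2 h; then H2O, 25 °C
Reagents that add atoms: none
Why: Chelation-controlled Lewis-acid ether cleavage (selective peri-O-demethylation): boron bound to the C-4 carbonyl can reach only the 5-methoxy oxygen in a six-membered chelate, chloride removes that methyl by SN2, and water hydrolyses chelate 6 to the hydrogen-bonded 5-phenol while the other five methoxy groups stay untouched at low temperature.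

**Compound list**
1 | 2,4,5-trimethoxyacetophenone | CC(=O)c1cc(OC)c(OC)cc1OC | starting material
2 | methyl 2,3,4-trimethoxybenzoate | COC(=O)c1ccc(OC)c(OC)c1OC | starting material
3 | sodium (Z)-3-oxo-1-(2,3,4-trimethoxyphenyl)-3-(2,4,5-trimethoxyphenyl)prop-1-en-1-olate (sodium enolate of 4) | [Na+].COc1cc(OC)c(OC)cc1C(=O)/C=C(\[O-])c1ccc(OC)c(OC)c1OC | intermediate (not isolated)
4 | 1-(2,4,5-trimethoxyphenyl)-3-(2,3,4-trimethoxyphenyl)propane-1,3-dione (mainly chelated enol) | COc1cc(OC)c(OC)cc1C(=O)CC(=O)c1ccc(OC)c(OC)c1OC | intermediate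
5 | 5,7,8-trimethoxy-2-(2,3,4-trimethoxyphenyl)-4H-chromen-4-one | COc1ccc(-c2cc(=O)c3c(OC)cc(OC)c(OC)c3o2)c(OC)c1OC | intermediate
6 | 5-(dichloroboryloxy)-7,8-dimethoxy-2-(2,3,4-trimethoxyphenyl)-4H-chromen-4-one (boron chelated to the C-4 carbonyl) | COc1ccc(-c2cc(=O)c3c(OB(Cl)Cl)cc(OC)c(OC)c3o2)c(OC)c1OC | intermediate (not isolated)
7 | serpyllin, 5-hydroxy-7,8-dimethoxy-2-(2,3,4-trimethoxyphenyl)-4H-chromen-4-one (achiral) | COc1ccc(-c2cc(=O)c3c(O)cc(OC)c(OC)c3o2)c(OC)c1OC | target

**Totals**
Total step count: 3. Longest linear sequence: 3 steps (1 or 2 → 4 → 5 → 7).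

**Steps most likely to fail**

Step 2 (highest risk, the proposed new reaction). The chelated enol is a weak nucleophile, back electron transfer may outrun cyclisation, and attack at the methoxy-bearing ortho carbon with loss of methanol would give the isomeric 6,7-dimethoxyflavone. The fallback uses known chemistry; it sets out from 2 and comes back to the route at 5. Commercial 1,2,3,5-tetramethoxybenzene F1 is treated with acetyl chloride and AlCl3 in Et2O. Friedel–Crafts acylation gives 2,3,4,6-tetramethoxyacetophenone F2 in the flask, and AlCl3 then cleaves the methoxy group flanked by the acetyl and a second methoxy group, giving 2-hydroxy-3,4,6-trimethoxyacetophenone F3. Claisen condensation of F3 with 2 (NaH, THF, reflux, then HCl) gives 1-(2-hydroxy-3,4,6-trimethoxyphenyl)-3-(2,3,4-trimethoxyphenyl)propane-1,3-dione F4. Acid cyclodehydration (cat. H2SO4, AcOH, 100 °C) closes ring C through the phenol oxygen to 5. The ring C–O bond is then made by carbonyl condensation instead of C–H functionalisation, at the cost of two extra steps.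

Step 3. BCl3 could cleave a second methoxy group or leave a stubborn boron chelate. The fallback sets out from 5 and comes back at 7. (NH4)2Ce(NO3)6 in MeCN/H2O at 0 °C oxidatively demethylates the para-related 5- and 8-methoxy groups of ring A (ring B has no para-dimethoxy pair) to 7-methoxy-2-(2,3,4-trimethoxyphenyl)-4H-chromene-4,5,8-trione F5. Na2S2O4 in EtOAc/H2O reduces this to 5,8-dihydroxy-7-methoxy-2-(2,3,4-trimethoxyphenyl)-4H-chromen-4-one F6. One equivalent of dimethyl sulfate with K2CO3 in acetone under N2 then methylates only the 8-OH, because the 5-OH is locked in its hydrogen bond to the C-4 carbonyl, giving 7.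

Step 1. The electron-rich, ortho-substituted ester may acylate slowly and let 1 self-condense. The fallback sets out from 1 and comes back at 4. Aldol addition of 1 (LiN(iPr)2, THF, −78 °C) to commercial 2,3,4-trimethoxybenzaldehyde F7 gives racemic 3-hydroxy-1-(2,4,5-trimethoxyphenyl)-3-(2,3,4-trimethoxyphenyl)propan-1-one F8. 2-Iodoxybenzoic acid in EtOAc at 75 °C oxidises the β-hydroxy ketone to 4, which erases the carbinol stereocentre.

**Further compounds**
F1 | step 2 | 1,2,3,5-tetramethoxybenzene | COc1cc(OC)c(OC)c(OC)c1
F2 | step 2 | 2,3,4,6-tetramethoxyacetophenone | CC(=O)c1c(OC)cc(OC)c(OC)c1OC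
F3 | step 2 | 2-hydroxy-3,4,6-trimethoxyacetophenone | CC(=O)c1c(O)c(OC)c(OC)cc1OC
F4 | step 2 | 1-(2-hydroxy-3,4,6-trimethoxyphenyl)-3-(2,3,4-trimethoxyphenyl)propane-1,3-dione | COc1cc(OC)c(OC)c(O)c1C(=O)CC(=O)c1ccc(OC)c(OC)c1OC
F5 | step 3 | 7-methoxy-2-(2,3,4-trimethoxyphenyl)-4H-chromene-4,5,8-trione | O=C1C=C(OC)C(=O)C2=C1C(=O)C=C(O2)c1ccc(OC)c(OC)c1OC
F6 | step 3 | 5,8-dihydroxy-7-methoxy-2-(2,3,4-trimethoxyphenyl)-4H-chromen-4-one | COc1ccc(-c2cc(=O)c3c(O)cc(OC)c(O)c3o2)c(OC)c1OC
F7 | step 1 | 2,3,4-trimethoxybenzaldehyde | COc1ccc(C=O)c(OC)c1OC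
F8 | step 1 | 3-hydroxy-1-(2,4,5-trimethoxyphenyl)-3-(2,3,4-trimethoxyphenyl)propan-1-one (racemic) | COc1cc(OC)c(OC)cc1C(=O)CC(O)c1ccc(OC)c(OC)c1OC
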